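The data were computed for substances that don't exist; noise was put on by code.

The trap in a percent yield is to read it against the whole charge of starting material, when the reagent may not reach that far.

| flask | starting material | reagent | temperature | remark | time |
|---|---|---|---|---|---|
| birch | 4.1 mM | 5 mM | 75 °C | run made earlier |  |
| larch | 6.8 mM | 5 mM | 88 °C | run made earlier |  |
| Tuesday's | 10 mM | 5.00 mM | 95 °C |  | 2.0 min |
| Wednesday's | 5.0 mM | 5.00 mM | 80 °C |  | 2.0 min |

Tuesday's charges less reagent than starting material, and the proposed first step takes one reagent for each starting material. So we carry the reagent ceiling, the charge of reagent as a fraction of the charge of starting material: 50.0% for Tuesday's, where reagent is the limiting reagent, but 100% for Wednesday's.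

| run | time / s | target / % | starting material / % |
|---|---|---|---|
| birch | 10.0 | 12.4 | 78.9 |
| birch | 12.0 | 15.5 | 76.4 |
| birch | 20.0 | 21.1 | 69.6 |
| birch | 40.0 | 26.7 | 60.2 |
| birch | 60.0 | 28.8 | 57.5 |
| larch | 10.0 | 16.4 | 71.6 |
| larch | 12.0 | 18.5 | 70.2 |
| larch | 20.0 | 19.9 | 66.4 |
| larch | 30.0 | 20.8 | 62.5 |
| larch | 50.0 | 22.2 | 57.5 |
| larch | 60.0 | 23.2 | 54.8 |

(standard deviation of a reading: 0.5 percentage points)

- steps that have been proposed: intermediate -> side product; starting material + reagent <-> intermediate; released group -> by-product carried off; intermediate <-> target + released group

The readings give the second factor, the target share, which is target over the starting material lost. It reads 0.678 at the end of birch but 0.513 at the end of larch, and larch differs from birch in two settings, being hotter and charged with more starting material.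

- the flask that ends with the higher amount of target, in percent of the starting material charged, or "neither" when 2 percentage points or less lies between them (Tuesday's / Wednesday's / neither)
- final target, as a percentage of the starting material charged, in Tuesday's
- final target, as a percentage of the starting material charged, in Wednesday's

Ceiling times the larch share gives 25.7% for Tuesday's, but this is a rough estimate and no bound, since Tuesday's differs from larch in both temperature and charge. Birch already read 28.8% of target, having lost 42.5% of its starting material, far under Wednesday's ceiling, and Wednesday's lies close to birch. So we commit to Wednesday's.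

The forecast also says Wednesday's, with 20% for Tuesday's, below our estimate, and 31% for Wednesday's, noting “reagent at half the starting material”.

The flask gives Wednesday's: 20.9% of target in Tuesday's and 30.3% in Wednesday's.

    intermediate → side product (k = 0.0180 /s, Ea = 86.0 kJ/mol)
    starting material + reagent ⇌ intermediate (K = 53.0 /M, k = 9.50 /M/s, Ea = 53.0 kJ/mol, ΔH = 12.0 kJ/mol)
    released group → by-product carried off (k = 0.0140 /s, Ea = 93.0 kJ/mol)
    intermediate ⇌ target + released group (K = 0.00240 M, k = 0.420 /s, Ea = 84.0 kJ/mol, ΔH = −32.0 kJ/mol)
    (constants at 80 °C)

At 2.00 min Tuesday's has lost 47.0% of its starting material against its ceiling of 50.0%, with a target share of 0.445. The neighbour flask is Tuesday's with 2.0 mM of reagent, so its ceiling is 20.0%, and times the larch share that gives 10.3%. That neighbour keeps 80% of its starting material and ends with 11.4% of target.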